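The data stem from a simulated flask with constants of no real substance; noise was put on by code.

Over the hours of Sunday's run, the solid substrate keeps falling while target stops rising.

- Sunday's: solid substrate 0.050 M; reagent 1.5 equiv; protic impurity 5 mM; the very flask that is asked about, followed so far
- flask: solid substrate 0.050 M; reagent 1.50 equiv; protic impurity 5.00 mM; time 6.0 d

Sunday's run (percent of the solid substrate charged)

| time / h | target / % | solid substrate / % |
|---|---|---|
| 1.33 | 1.8 | 71.3 |
| 2.50 | 6.2 | 63.6 |
| 4.00 | 7.7 | 53.9 |
| 6.00 | 10.0 | 45.9 |
| 10.0 | 10.9 | 39.9 |
| 15.0 | 9.6 | 36.1 |

(standard deviation of a reading: 1 percentage point)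

- the numbers in the tables scatter by 1 percentage point (one standard deviation)
- at the start none of the solid substrate is in solution
- a reading or a percentage of target counts all its forms, free or not

1. when, up to 6.0 d, the flask holds most target
2. the amount of target, in percent of the solid substrate charged, at that time

The time of the maximum need not be known closely: in Sunday's run target reads 10.0%, 10.9% and 9.6% at 6.00 h, 10.0 h and 15.0 h, so an error of hours shifts the height by about the scatter of 1 percentage point. The protic impurity is charged at 10.0% of the substrate, close to that height, but one run does not separate a cap from a coincidence. The reagent charge needs a closer look. In Sunday's run the ratio of target gained to solid substrate lost reads 0.571 between 1.33 h and 2.50 h, then 0.150 between 6.00 h and 10.0 h, a fall that comes with 36.1% of the solid substrate still reading at 15.0 h, so this reckoning ties the height to the reagent charge. The top reading of target, counted one to one, equals 7.27% of the charged reagent; this share, target standing at its height per reagent charged, is the reagent catch. The reckoning commits to about 10.9% at 0.42 d.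

The forecast gave 10.7% at 0.45 d, “a broad maximum”. The flask gives 10.6% at 0.403 d.

    reagent → side product (k = 0.277 h⁻¹)
    dissolved substrate + reagent → target (k = 3.54 M⁻¹ h⁻¹)
    solid product ⇌ target, rate k3*(cs3 - [target]) while solid is left; crystals form when [target] > cs3 (solubility = 1.60 mM, k = 2.48 h⁻¹)
    solid substrate + protic impurity → quenched substrate (k = 993 M⁻¹ h⁻¹)
    target ⇌ isomer of the product (K = 5.71, k = 0.176 h⁻¹)
    reagent + target ⇌ idle adduct, settled at all times (K = 15.0 M⁻¹)
    solid substrate ⇌ dissolved substrate, rate k7*(cs7 - [dissolved substrate]) while solid is left; crystals form when [dissolved substrate] > cs7 (solubility = 19.0 mM, k = 0.424 h⁻¹)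

Just after the start, reagent in this flask goes to side product 680 times faster than to target. At 0.403 d, 4.63% of its charge is free and the catch stands at 7.06%. For the neighbouring flask charged with 6.00 equiv of reagent, the catch from Sunday's run gives 43.6%, and that flask reaches 41.9%.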